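The route cuts ring A of the C6-linked flavone (unit 1) instead of the crowded C6–C8'' biaryl bond. Ring A bears OH, aryl and OH on C5, C6 and C7 beside an unsubstituted C8, which is the array that a vinylketene and an aryl siloxyalkyne assemble. In one operation, a 6-diazoacetyl-2-anisylpyran-4-one and dibenzylacacetin carrying a silyloxyethynyl group on C8'' give the full biflavone. The sequence is Wolff shift (C8–C8a), cycloaddition (C5–C6, C7–C8) and electrocyclization (C4a–C5). The alkyne carbon bonded to unit 2 must become C6, so no 6/8 isomer can arise. Visible light spares the flavone and pyranone chromophores. Two deprotections finish the synthesis.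

Key step: step 9

Assumption: the target SMILES fixes no configuration at the C6–C8'' axis and the molecule has no stereocentre, so the route aims at the racemic atropisomer mixture.

Step 1
Reactants: 1 4-methoxyacetophenone
Product: 2 1-(4-methoxyphenyl)butane-1,3-dione
Conditions: NaH (2.2 equiv), EtOAc (3 equiv), THF, reflux; aq HCl work-up
Reagents that add atoms: ethyl acetate, CCOC(C)=O
Why: Crossed Claisen condensation in which the ketone enolate is acylated by ethyl acetate and irreversible deprotonation of the 1,3-diketone pulls the equilibrium to product.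

Step 2
Reactants: 2 1-(4-methoxyphenyl)butane-1,3-dione; 3 diethyl oxalate
Product: 6 6-(4-methoxyphenyl)-4-oxo-4H-pyran-2-carboxylic acid, via triketo ester 4 (not isolated), via pyranone ethyl ester 5 (not isolated)
Conditions: NaOEt (2.2 equiv), EtOH, 0 °C to reflux; then conc. aq HCl, reflux
Reagents that add atoms: water, O
Why: Claisen condensation at the terminal methyl group (acylation at the central carbon is reversible, whereas the terminal adduct is held as a stable dienolate salt), then acid-catalysed cyclodehydration of the 1,3,5-tricarbonyl chain to the 4-pyranone and ester hydrolysis, the classical entry to 6-arylcomanic acids.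

Step 3
Reactants: 6 6-(4-methoxyphenyl)-4-oxo-4H-pyran-2-carboxylic acid
Product: 8 6-(diazoacetyl)-2-(4-methoxyphenyl)-4H-pyran-4-one, via acid chloride 7 (not isolated)
Conditions: (COCl)2, DMF (cat.), CH2Cl2, 0 °C to rt, concentrate; then Me3SiCHN2 (1.5 equiv), MeCN/THF, 0 °C, dark; AcOH quench
Reagents that add atoms: (trimethylsilyl)diazomethane, C[Si](C)(C)C=[N+]=[N-]; oxalyl chloride, O=C(Cl)C(=O)Cl (chlorine of intermediate 7 only)
Why: Acid chloride formation followed by Arndt–Eistert-type C-acylation of the diazoalkane with chloride removing the silyl group, where the bulky silyl reagent in small excess at 0 °C replaces diazomethane and keeps dipolar cycloaddition to the activated C5=C6 bond of the pyranone slow relative to acylation.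

Step 4
Reactants: 9 acacetin
Product: 10 5,7-bis(benzyloxy)-2-(4-methoxyphenyl)chromen-4-one
Conditions: BnBr (3 equiv), K2CO3 (4 equiv), DMF, 80 °C
Reagents that add atoms: benzyl bromide, BrCc1ccccc1
Why: Williamson etherification in which the acidic 7-hydroxyl reacts first and excess reagent with heat in DMF also alkylates the chelated 5-hydroxyl.

Step 5
Reactants: 10 5,7-bis(benzyloxy)-2-(4-methoxyphenyl)chromen-4-one
Product: 11 5,7-bis(benzyloxy)-8-iodo-2-(4-methoxyphenyl)chromen-4-one
Conditions: NIS (1.05 equiv), CF3CO2H (cat.), MeCN/CH2Cl2, 0 °C to rt, dark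
Reagents that add atoms: N-iodosuccinimide, O=C1CCC(=O)N1I
Why: Electrophilic aromatic iodination of the phloroglucinol-type ring A, which in fully alkylated 5,7-dioxygenated flavones goes to C8 because C6 is shielded between two benzyloxy groups while C8 has only one alkoxy neighbour and the ring oxygen.

Step 6
Reactants: 11 5,7-bis(benzyloxy)-8-iodo-2-(4-methoxyphenyl)chromen-4-one; 12 ethynyltrimethylsilane
Product: 13 5,7-bis(benzyloxy)-2-(4-methoxyphenyl)-8-[(trimethylsilyl)ethynyl]chromen-4-one
Conditions: PdCl2(PPh3)2 (5 mol %), CuI (10 mol %), Et3N, DMF, 65 °C, sealed vessel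
Reagents that add atoms: none
Why: Sonogashira coupling (oxidative addition of zerovalent palladium to the aryl iodide, transmetalation from the copper acetylide, reductive elimination), a reaction that 8-iodoflavones undergo despite their two ortho oxygen substituents because the alkyne is sterically slim.

Step 7
Reactants: 13 5,7-bis(benzyloxy)-2-(4-methoxyphenyl)-8-[(trimethylsilyl)ethynyl]chromen-4-one
Product: 14 5,7-bis(benzyloxy)-8-ethynyl-2-(4-methoxyphenyl)chromen-4-one
Conditions: K2CO3 (0.2 equiv), MeOH/CH2Cl2, rt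
Reagents that add atoms: none
Why: Methoxide-catalysed protodesilylation of the alkynylsilane, mild enough to leave the flavone and the ethers untouched, while the benzyl group on O7 prevents cyclization to a furan.

Step 8
Reactants: 14 5,7-bis(benzyloxy)-8-ethynyl-2-(4-methoxyphenyl)chromen-4-one
Product: 17 5,7-bis(benzyloxy)-2-(4-methoxyphenyl)-8-[(triisopropylsilyloxy)ethynyl]chromen-4-one, via lithium acetylide 15 (not isolated), via lithium ynolate 16 (not isolated)
Conditions: LiN(SiMe3)2 (1.1 equiv), THF, −78 °C; t-BuOOLi (from anhydrous t-BuOOH and LiN(SiMe3)2, 1.1 equiv), −78 to 0 °C; i-Pr3SiOTf (1.2 equiv), −78 to 0 °C; aq NaHCO3; fast filtration through Et3N-deactivated silica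
Reagents that add atoms: tert-butyl hydroperoxide, CC(C)(C)OO; triisopropylsilyl trifluoromethanesulfonate, CC(C)[Si](C(C)C)(C(C)C)OS(=O)(=O)C(F)(F)F; lithium hexamethyldisilazide, [Li+].C[Si](C)(C)[N-][Si](C)(C)C (lithium of 15 and 16 only)
Why: Oxidation of a lithium acetylide by lithium tert-butyl peroxide (attack of the acetylide on the peroxide oxygen with loss of tert-butoxide) is the standard conversion of terminal alkynes into ynolates, the bulky silyl triflate traps the ynolate on oxygen, and the non-nucleophilic amide base at low temperature spares the poorly electrophilic vinylogous-ester carbonyl of the flavone.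

Step 9
Reactants: 8 6-(diazoacetyl)-2-(4-methoxyphenyl)-4H-pyran-4-one; 17 5,7-bis(benzyloxy)-2-(4-methoxyphenyl)-8-[(triisopropylsilyloxy)ethynyl]chromen-4-one
Product: 22 5-hydroxy-7-(triisopropylsilyloxy)-5'',7''-bis(benzyloxy)-4',4'''-dimethoxy-6,8''-biflavone, via pyranonylketene 18 (not isolated), via cyclobutenone 19 (not isolated), via dienylketene 20 (not isolated), via cyclohexadienone 21 (not isolated)
Conditions: 17 (1.0 equiv), 8 (1.5 equiv, slow addition), anhydrous degassed ClCH2CH2Cl, blue LEDs (ca. 440 nm), 25 °C; then dark, 80 °C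
Reagents that add atoms: none
Why: Blue light is absorbed by the diazoketone but not by the flavone or the 4-pyranone, so it expels N2 and the Wolff 1,2-shift of the pyranonyl group (new C8–C8a bond) gives ketene 18. The siloxyalkyne is polarized by its oxygen so that the aryl-bearing carbon is the nucleophile; it attacks the ketene carbonyl carbon, and the (2+2) cycloaddition gives cyclobutenone 19, setting C5–C6 and C7–C8. On heating, reversible four-electron electrocyclic opening gives dienylketene 20, and the isomer with the pyranone cis to the ketene arm closes the six-membered ring A by six-electron electrocyclization of the ketene carbon onto pyranone C5 (C4a–C5), which is the nucleophilic β-carbon of the ring enol ether and the only carbon neighbour of C6, after which enolization of 21 gives the chelated C5 phenol. This is the Danheiser benzannulation in its diazoketone variant, established for vinyl, aryl and heteroaryl diazoketones with siloxyalkynes, and the 4-pyranone is a new member of that class as the ene component. No stereocentre is formed, and the hindered axis arises racemic without any biaryl coupling because unit 2 rides on an sp2 carbon throughout. The step needs three things: regiocontrol in the cycloaddition (secured by the alkyne polarization, which puts unit 2 on C6 and silyloxy on C7), selective excitation (secured by the wavelength), and suppression of ketene dimerization and product O-acylation (secured by slow addition of 8 and by the hydrogen-bonded, flanked C5 hydroxyl).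

Step 10
Reactants: 22 5-hydroxy-7-(triisopropylsilyloxy)-5'',7''-bis(benzyloxy)-4',4'''-dimethoxy-6,8''-biflavone
Product: 23 5,7-dihydroxy-5'',7''-bis(benzyloxy)-4',4'''-dimethoxy-6,8''-biflavone
Conditions: Bu4NF (1.1 equiv), AcOH (1.1 equiv), THF, 0 °C
Reagents that add atoms: none
Why: Fluoride-induced cleavage of the aryl silyl ether, driven by the Si–F bond and eased by the good 7-phenoxide leaving group, with acetic acid as buffer and with benzyl and methyl ethers inert.

Step 11
Reactants: 23 5,7-dihydroxy-5'',7''-bis(benzyloxy)-4',4'''-dimethoxy-6,8''-biflavone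
Product: 24 5,7,5'',7''-tetrahydroxy-4',4'''-dimethoxy-6,8''-biflavone (CNP0226117.0)
Conditions: H2 (1 atm), 10% Pd/C, THF/MeOH, rt
Reagents that add atoms: none
Why: Catalytic hydrogenolysis of the two benzylic C–O bonds, which at atmospheric pressure and room temperature leaves the flavone C2=C3 bonds and the aryl methyl ethers intact.

Compound list
1 | 4-methoxyacetophenone | COc1ccc(cc1)C(C)=O | starting material
2 | 1-(4-methoxyphenyl)butane-1,3-dione | COc1ccc(cc1)C(=O)CC(C)=O | intermediate
3 | diethyl oxalate | CCOC(=O)C(=O)OCC | starting material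
4 | ethyl 6-(4-methoxyphenyl)-2,4,6-trioxohexanoate (sodium dienolate in the flask, drawn neutral) | CCOC(=O)C(=O)CC(=O)CC(=O)c1ccc(OC)cc1 | intermediate
5 | ethyl 6-(4-methoxyphenyl)-4-oxo-4H-pyran-2-carboxylate | CCOC(=O)c1cc(=O)cc(o1)-c1ccc(OC)cc1 | intermediate
6 | 6-(4-methoxyphenyl)-4-oxo-4H-pyran-2-carboxylic acid | COc1ccc(cc1)-c1cc(=O)cc(o1)C(=O)O | intermediate
7 | 6-(4-methoxyphenyl)-4-oxo-4H-pyran-2-carbonyl chloride | COc1ccc(cc1)-c1cc(=O)cc(o1)C(=O)Cl | intermediate
8 | 6-(diazoacetyl)-2-(4-methoxyphenyl)-4H-pyran-4-one | COc1ccc(cc1)-c1cc(=O)cc(o1)C(=O)C=[N+]=[N-] | intermediate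
9 | acacetin, 5,7-dihydroxy-2-(4-methoxyphenyl)chromen-4-one | COc1ccc(cc1)-c1cc(=O)c2c(O)cc(O)cc2o1 | starting material
10 | 5,7-bis(benzyloxy)-2-(4-methoxyphenyl)chromen-4-one | COc1ccc(cc1)-c1cc(=O)c2c(OCc3ccccc3)cc(OCc3ccccc3)cc2o1 | intermediate
11 | 5,7-bis(benzyloxy)-8-iodo-2-(4-methoxyphenyl)chromen-4-one | COc1ccc(cc1)-c1cc(=O)c2c(OCc3ccccc3)cc(OCc3ccccc3)c(I)c2o1 | intermediate
12 | ethynyltrimethylsilane | C#C[Si](C)(C)C | starting material
13 | 5,7-bis(benzyloxy)-2-(4-methoxyphenyl)-8-[(trimethylsilyl)ethynyl]chromen-4-one | COc1ccc(cc1)-c1cc(=O)c2c(OCc3ccccc3)cc(OCc3ccccc3)c(C#C[Si](C)(C)C)c2o1 | intermediate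
14 | 5,7-bis(benzyloxy)-8-ethynyl-2-(4-methoxyphenyl)chromen-4-one | COc1ccc(cc1)-c1cc(=O)c2c(OCc3ccccc3)cc(OCc3ccccc3)c(C#C)c2o1 | intermediate
15 | lithium acetylide of 14 | COc1ccc(cc1)-c1cc(=O)c2c(OCc3ccccc3)cc(OCc3ccccc3)c(C#[C-])c2o1.[Li+] | intermediate
16 | lithium ynolate, lithium 2-(flavon-8-yl)ethynolate | COc1ccc(cc1)-c1cc(=O)c2c(OCc3ccccc3)cc(OCc3ccccc3)c(C#C[O-])c2o1.[Li+] | intermediate
17 | 5,7-bis(benzyloxy)-2-(4-methoxyphenyl)-8-[(triisopropylsilyloxy)ethynyl]chromen-4-one | COc1ccc(cc1)-c1cc(=O)c2c(OCc3ccccc3)cc(OCc3ccccc3)c(C#CO[Si](C(C)C)(C(C)C)C(C)C)c2o1 | intermediate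
18 | [6-(4-methoxyphenyl)-4-oxo-4H-pyran-2-yl]ketene | COc1ccc(cc1)-c1cc(=O)cc(o1)C=C=O | intermediate
19 | 2-(flavon-8-yl)-4-(pyranon-6-yl)-3-(triisopropylsilyloxy)cyclobut-2-en-1-one (racemic at C4) | COc1ccc(cc1)-c1cc(=O)cc(o1)C1C(=O)C(=C1O[Si](C(C)C)(C(C)C)C(C)C)c1c(OCc2ccccc2)cc(OCc2ccccc2)c2c(=O)cc(oc12)-c1ccc(OC)cc1 | intermediate
20 | dienylketene, 2-(flavon-8-yl)-4-(pyranon-6-yl)-3-(triisopropylsilyloxy)buta-1,3-dien-1-one, pyranonyl group cis to the ketene arm | COc1ccc(cc1)-c1cc(=O)cc(o1)/C=C(O[Si](C(C)C)(C(C)C)C(C)C)\C(=C=O)c1c(OCc2ccccc2)cc(OCc2ccccc2)c2c(=O)cc(oc12)-c1ccc(OC)cc1 | intermediate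
21 | 4a-H cyclohexadienone tautomer of 22 (racemic at C4a) | COc1ccc(cc1)C1=CC(=O)C2C(=O)C(=C(O[Si](C(C)C)(C(C)C)C(C)C)C=C2O1)c1c(OCc2ccccc2)cc(OCc2ccccc2)c2c(=O)cc(oc12)-c1ccc(OC)cc1 | intermediate
22 | 5-hydroxy-7-(triisopropylsilyloxy)-5'',7''-bis(benzyloxy)-4',4'''-dimethoxy-6,8''-biflavone (racemic axis) | COc1ccc(cc1)-c1cc(=O)c2c(O)c(-c3c(OCc4ccccc4)cc(OCc4ccccc4)c4c(=O)cc(-c5ccc(OC)cc5)oc34)c(O[Si](C(C)C)(C(C)C)C(C)C)cc2o1 | intermediate
23 | 5,7-dihydroxy-5'',7''-bis(benzyloxy)-4',4'''-dimethoxy-6,8''-biflavone | COc1ccc(cc1)-c1cc(=O)c2c(O)c(-c3c(OCc4ccccc4)cc(OCc4ccccc4)c4c(=O)cc(-c5ccc(OC)cc5)oc34)c(O)cc2o1 | intermediate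
24 | 5,7,5'',7''-tetrahydroxy-4',4'''-dimethoxy-6,8''-biflavone (CNP0226117.0) | COc1ccc(-c2cc(=O)c3c(O)c(-c4c(O)cc(O)c5c(=O)cc(-c6ccc(OC)cc6)oc45)c(O)cc3o2)cc1 | target

Total step count: 11.
Longest linear sequence: 8 steps (acacetin 9 through steps 4 to 11).

Steps most likely to fail

1. Step 9.
- **What may go wrong:** capture of the ketene by the alkyne, which is flanked on both ortho positions, may be slow. Ketene dimerization or hydration could then take over, or the cascade could stall before ring opening and closure.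
- **Fallback:** it sets out from 11 and 9, rejoins the route at 24, and gives up the annulation for a cross-coupling of two intact flavones.
  - Miyaura borylation of 11 (B2pin2, PdCl2(dppf), KOAc, dioxane, 90 °C) would give 5,7-bis(benzyloxy)-2-(4-methoxyphenyl)-8-(pinacolboryl)chromen-4-one F1.
  - In parallel, 9 is benzylated only at its acidic 7-hydroxyl (BnBr, one equivalent, K2CO3, acetone) to 7-O-benzylacacetin F2.
  - Iodination ortho to the free chelated 5-hydroxyl (BnMe3NICl2, CaCO3, CH2Cl2/MeOH) gives 7-benzyloxy-5-hydroxy-6-iodo-2-(4-methoxyphenyl)chromen-4-one F3.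
  - Suzuki–Miyaura coupling of F1 with F3 (Pd2(dba)3, SPhos, K3PO4, toluene/water, 100 °C) should give the 7,5'',7''-tribenzyl ether of the target F4.
  - The conditions of step 11 convert F4 into 24.

2. Step 8.
- **What may go wrong:** the acetylide or the peroxide anion may add to the chromone, the amide base may metalate C3, or the ynolate may be silylated on carbon.
- **Fallback:** it sets out from 11, rejoins at 23, and avoids any strong base by bringing in the oxygenated alkyne ready-made.
  - Sonogashira coupling of 11 with tert-butoxyacetylene (PdCl2(PPh3)2, CuI, i-Pr2NH, THF, 25 to 40 °C, below the retro-ene threshold of the product) would give 5,7-bis(benzyloxy)-8-(tert-butoxyethynyl)-2-(4-methoxyphenyl)chromen-4-one F5.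
  - Benzannulation of F5 with 8 under the conditions of step 9 follows, with irradiation at 25 °C carried on until F5 is consumed and heating only afterwards. This is the alkoxyalkyne variant of the same reaction and should give the 7-O-tert-butyl analogue of 22 F6.
  - CF3CO2H in CH2Cl2 at rt cleaves F6 to 23.

3. Step 3.
- **What may go wrong:** the diazoalkane may undergo dipolar cycloaddition across the doubly activated C5=C6 bond of the pyranone, or residual HCl may hydrochlorinate the diazo group.
- **Fallback:** it sets out from 2, rejoins at 8, and installs the diazo group by transfer onto a methyl ketone, so that no diazoalkane and no acid chloride are present.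
  - The dianion of 2 (LiN(SiMe3)2, 2.5 equiv, THF, −78 to 0 °C) is acylated at its terminal carbon with methyl 2,2-dimethoxypropanoate to give 6,6-dimethoxy-1-(4-methoxyphenyl)heptane-1,3,5-trione F7.
  - Aqueous HCl in AcOH at 80 °C cyclodehydrates F7 and unmasks the ketone, giving 6-acetyl-2-(4-methoxyphenyl)-4H-pyran-4-one F8.
  - Detrifluoroacetylative diazo transfer follows. LiN(SiMe3)2 and CF3CO2CH2CF3 at −78 °C give 4,4,4-trifluoro-1-[6-(4-methoxyphenyl)-4-oxo-4H-pyran-2-yl]butane-1,3-dione F9, and MsN3, Et3N and water in MeCN then deliver 8.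

Further compounds
F1 | step 9 | 5,7-bis(benzyloxy)-2-(4-methoxyphenyl)-8-(4,4,5,5-tetramethyl-1,3,2-dioxaborolan-2-yl)chromen-4-one | COc1ccc(cc1)-c1cc(=O)c2c(OCc3ccccc3)cc(OCc3ccccc3)c(B3OC(C)(C)C(C)(C)O3)c2o1
F2 | step 9 | 7-O-benzylacacetin, 7-benzyloxy-5-hydroxy-2-(4-methoxyphenyl)chromen-4-one | COc1ccc(cc1)-c1cc(=O)c2c(O)cc(OCc3ccccc3)cc2o1
F3 | step 9 | 7-benzyloxy-5-hydroxy-6-iodo-2-(4-methoxyphenyl)chromen-4-one | COc1ccc(cc1)-c1cc(=O)c2c(O)c(I)c(OCc3ccccc3)cc2o1
F4 | step 9 | 5-hydroxy-7,5'',7''-tris(benzyloxy)-4',4'''-dimethoxy-6,8''-biflavone | COc1ccc(cc1)-c1cc(=O)c2c(O)c(-c3c(OCc4ccccc4)cc(OCc4ccccc4)c4c(=O)cc(-c5ccc(OC)cc5)oc34)c(OCc3ccccc3)cc2o1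
F5 | step 8 | 5,7-bis(benzyloxy)-8-(tert-butoxyethynyl)-2-(4-methoxyphenyl)chromen-4-one | COc1ccc(cc1)-c1cc(=O)c2c(OCc3ccccc3)cc(OCc3ccccc3)c(C#COC(C)(C)C)c2o1
F6 | step 8 | 7-tert-butoxy-5-hydroxy-5'',7''-bis(benzyloxy)-4',4'''-dimethoxy-6,8''-biflavone | COc1ccc(cc1)-c1cc(=O)c2c(O)c(-c3c(OCc4ccccc4)cc(OCc4ccccc4)c4c(=O)cc(-c5ccc(OC)cc5)oc34)c(OC(C)(C)C)cc2o1
F7 | step 3 | 6,6-dimethoxy-1-(4-methoxyphenyl)heptane-1,3,5-trione | COc1ccc(cc1)C(=O)CC(=O)CC(=O)C(C)(OC)OC
F8 | step 3 | 6-acetyl-2-(4-methoxyphenyl)-4H-pyran-4-one | COc1ccc(cc1)-c1cc(=O)cc(o1)C(C)=O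
F9 | step 3 | 4,4,4-trifluoro-1-[6-(4-methoxyphenyl)-4-oxo-4H-pyran-2-yl]butane-1,3-dione | COc1ccc(cc1)-c1cc(=O)cc(o1)C(=O)CC(=O)C(F)(F)F
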